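The route cuts the C9–C10 single bond (carotenoid numbering) between two alkenes of the retro-polyene. The key step exploits the unit C7(=ring A)–C8H=C9(CH3): in a C13 enyne the alkyne C8≡C9–CH3 hangs on the ring A ylidene carbon C7. Hydrozirconation sets C8=C9 as E with the metal on C9, and a Negishi coupling joins this alkenyl metal to the C10 terminus of a C27 (E)-vinyl iodide. One operation thus builds the trisubstituted alkene and the C9–C10 bond. The C27 iodide comes from the ring B enyne and a symmetric C14 hexaenyl diiodide by the same reaction.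

Key step: step 14

Remark: ring A is the dienylidene end (C1–C6) and ring B the hydroxylated end (C1'–C6'); the sense of induction in step 5 is assumed to follow the usual Noyori model with the enone C=C in the place of the aryl group, and the enantiomeric ligand would be used if it proved opposite.

**Central C14 diiodide**

Step 1
Reactants: 1 (2E)-3-methylpent-2-en-4-yn-1-ol
Product: 2 (2E,4E)-3-methyl-5-(tributylstannyl)penta-2,4-dien-1-ol
Conditions: Bu3SnH, PdCl2(PPh3)2 (2 mol %), THF, 0 °C
Reagents that add atoms: tributyltin hydride CCCC[SnH](CCCC)CCCC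
Why: Palladium-catalysed hydrostannation adds H and SnBu3 syn across the terminal alkyne, and the 3-methyl branch should steer tin to the terminal carbon, so the (4E)-stannane is expected (minor internal regioisomer removed on silica).

Step 2
Reactants: 2 (2E,4E)-3-methyl-5-(tributylstannyl)penta-2,4-dien-1-ol
Product: 3 (2E,4E)-3-methyl-5-(tributylstannyl)penta-2,4-dienal
Conditions: MnO2, CH2Cl2, rt
Reagents that add atoms: none
Why: Allylic oxidation with MnO2 should give the dienal without touching the C–Sn bond or the alkene geometry.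

Step 3
Reactants: 3 (2E,4E)-3-methyl-5-(tributylstannyl)penta-2,4-dienal (two molecules)
Product: 4 (2E,4E,6E,8E)-3,8-dimethyldeca-2,4,6,8-tetraenedial
Conditions: CuCl (3 equiv), DMF, rt, dark
Reagents that add atoms: none
Why: Copper-mediated oxidative homocoupling of the alkenylstannane (tin-to-copper exchange, then dimerisation of the alkenylcopper with retention) should give the symmetric all-E dial and with it the central C15–C15' bond.

Step 4
Reactants: 4 (2E,4E,6E,8E)-3,8-dimethyldeca-2,4,6,8-tetraenedial
Product: 5 (1E,3E,5E,7E,9E,11E)-1,12-diiodo-4,9-dimethyldodeca-1,3,5,7,9,11-hexaene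
Conditions: CHI3, CrCl2, THF–dioxane, 0 °C to rt, dark
Reagents that add atoms: iodoform IC(I)I
Why: Twofold Takai–Utimoto iodo-olefination turns each CHO into an (E)-CH=CHI unit, the E geometry arising from the anti elimination of the gem-dichromium adduct.

**Ring B enyne and C27 iodide**

Step 5
Reactants: 6 ketoisophorone (2,6,6-trimethylcyclohex-2-ene-1,4-dione)
Product: 7 (4S)-4-hydroxy-2,6,6-trimethylcyclohex-2-en-1-one
Conditions: RuCl[(S,S)-TsDPEN](p-cymene) (1 mol %), i-PrOH, rt
Reagents that add atoms: none
Why: Noyori asymmetric transfer hydrogenation reduces the less hindered C4 carbonyl of the ene-dione, and the chiral catalyst sets the single stereocentre (later C3') as S by face-selective hydride delivery.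

Step 6
Reactants: 7 (4S)-4-hydroxy-2,6,6-trimethylcyclohex-2-en-1-one
Product: 8 (4S)-4-[(tert-butyldimethylsilyl)oxy]-2,6,6-trimethylcyclohex-2-en-1-one
Conditions: TBSCl, imidazole, DMF, rt
Reagents that add atoms: tert-butyldimethylsilyl chloride CC(C)(C)[Si](C)(C)Cl
Why: Standard silylation masks the secondary allylic alcohol for the organometallic and phosphine steps that follow and leaves the stereocentre untouched.

Step 7
Reactants: 8 (4S)-4-[(tert-butyldimethylsilyl)oxy]-2,6,6-trimethylcyclohex-2-en-1-one
Product: 9 (4S)-4-[(tert-butyldimethylsilyl)oxy]-1-ethynyl-2,6,6-trimethylcyclohex-2-en-1-ol (both C1 epimers)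
Conditions: HC≡CMgBr (3 equiv), THF, 0 °C to rt; aq. NH4Cl
Reagents that add atoms: ethynylmagnesium bromide C#C[Mg]Br
Why: Grignard 1,2-addition of the small ethynyl nucleophile to the hindered enone carbonyl gives the tertiary propargylic alcohol, whose new carbinol centre is formed as an epimer mixture and is erased in step 8.

Step 8
Reactants: 9 (4S)-4-[(tert-butyldimethylsilyl)oxy]-1-ethynyl-2,6,6-trimethylcyclohex-2-en-1-ol
Product: 10 (2E)-2-[(4S)-4-[(tert-butyldimethylsilyl)oxy]-2,6,6-trimethylcyclohex-2-en-1-ylidene]acetaldehyde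
Conditions: MoO2(acac)2, AuCl(PPh3), AgOTf (2 mol % each), toluene, rt; separation of the exocyclic isomers on silica
Reagents that add atoms: none
Why: Meyer–Schuster rearrangement (1,3-oxygen shift to the allenol, then tautomerisation) gives the ylidene-acetaldehyde, a Rupe dehydration being impossible because neither neighbour of the carbinol carbon bears hydrogen; both exocyclic isomers are expected, the (E)-isomer (CHO syn to the gem-dimethyl carbon) is isolated and the other is recycled by iodine-catalysed equilibration.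

Step 9
Reactants: 10 (2E)-2-[(4S)-4-[(tert-butyldimethylsilyl)oxy]-2,6,6-trimethylcyclohex-2-en-1-ylidene]acetaldehyde
Product: 11 tert-butyl{[(1S,4E)-4-(3,3-dibromoprop-2-en-1-ylidene)-3,5,5-trimethylcyclohex-2-en-1-yl]oxy}dimethylsilane
Conditions: CBr4, PPh3, CH2Cl2, 0 °C
Reagents that add atoms: tetrabromomethane BrC(Br)(Br)Br
Why: Corey–Fuchs dibromo-olefination with Ph3P=CBr2 converts the aldehyde into the 1,1-dibromoalkene under neutral conditions that should not disturb the exocyclic geometry.

Step 10
Reactants: 11 tert-butyl{[(1S,4E)-4-(3,3-dibromoprop-2-en-1-ylidene)-3,5,5-trimethylcyclohex-2-en-1-yl]oxy}dimethylsilane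
Product: 13 tert-butyl{[(1S,4E)-4-(but-2-yn-1-ylidene)-3,5,5-trimethylcyclohex-2-en-1-yl]oxy}dimethylsilane (ring B enyne), via lithium acetylide 12 (not isolated)
Conditions: n-BuLi (2.1 equiv), THF, −78 °C; MeI, −78 °C to rt
Reagents that add atoms: iodomethane CI
Why: In the second Corey–Fuchs stage, Br/Li exchange and Fritsch–Buttenberg–Wiechell rearrangement give the lithium acetylide, which MeI methylates on carbon to the methyl-capped enyne.

Step 11
Reactants: 13 ring B enyne; 5 (1E,3E,5E,7E,9E,11E)-1,12-diiodo-4,9-dimethyldodeca-1,3,5,7,9,11-hexaene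
Product: 16 tert-butyl{[(1S,4E)-4-[(2E,4E,6E,8E,10E,12E,14E)-15-iodo-3,7,12-trimethylpentadeca-2,4,6,8,10,12,14-heptaen-1-ylidene]-3,5,5-trimethylcyclohex-2-en-1-yl]oxy}dimethylsilane (C27 iodide), via alkenylzirconocene chloride 14 (not isolated), via alkenylzinc chloride 15 (not isolated)
Conditions: Cp2Zr(H)Cl (1.2 equiv), THF, rt to 40 °C; ZnCl2 (1.2 equiv), 0 °C; 5 (3 equiv), Pd(PPh3)4 (5 mol %), THF, rt, dark
Reagents that add atoms: none
Why: Hydrozirconation adds Zr–H syn across the alkyne with zirconium on the less hindered methyl-bearing carbon C9', and zinc-assisted Negishi coupling with retention at both partners joins C9' to C10', a threefold excess of the symmetric diiodide favouring mono-coupling.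

**Ring A enyne**

Step 12
Reactants: 17 safranal (2,6,6-trimethylcyclohexa-1,3-diene-1-carbaldehyde)
Product: 18 1-(2,6,6-trimethylcyclohexa-1,3-dien-1-yl)but-2-yn-1-ol (racemic)
Conditions: CH3C≡CMgBr, THF, 0 °C; aq. NH4Cl
Reagents that add atoms: 1-propynylmagnesium bromide CC#C[Mg]Br
Why: Grignard 1,2-addition of the propynyl nucleophile to the aldehyde gives the dienyl propargyl carbinol, whose carbinol centre is erased in step 13.

Step 13
Reactants: 18 1-(2,6,6-trimethylcyclohexa-1,3-dien-1-yl)but-2-yn-1-ol
Product: 20 (6Z)-6-(but-2-yn-1-ylidene)-1,5,5-trimethylcyclohexa-1,3-diene (ring A enyne), via mesylate 19 (not isolated)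
Conditions: MsCl, Et3N, CH2Cl2, −40 °C; DBU, −40 to 0 °C; AgNO3-impregnated silica
Reagents that add atoms: none
Why: Mesylation and base-induced 1,6-elimination (loss of the C7 leaving group and of a ring C2 hydrogen through the diene, as in the dehydration of retinol to anhydroretinol) should give the cross-conjugated triene of ring A; both exocyclic isomers are expected and the (Z)-isomer (alkyne syn to the gem-dimethyl carbon) is isolated.

**Union and deprotection**

Step 14
Reactants: 20 ring A enyne; 16 C27 iodide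
Product: 23 O-tert-butyldimethylsilyl ether of the target, via alkenylzirconocene chloride 21 (not isolated), via alkenylzinc chloride 22 (not isolated)
Conditions: Cp2Zr(H)Cl (1.2 equiv), THF, rt, dark; ZnCl2 (1.2 equiv), 0 °C; 16 (0.8 equiv), Pd(PPh3)4 (5 mol %), THF, rt, dark
Reagents that add atoms: none
Why: Cp2Zr(H)Cl adds H and Zr syn across C8≡C9 of 20 with zirconium on the methyl-bearing C9 (the less hindered alkyne carbon, the ratio being improved by equilibration with a slight excess of reagent), so C8=C9 forms with C7 trans to the metal; transmetalation to zinc and a palladium cycle (oxidative addition into the C10–I bond of 16, transmetalation, reductive elimination) then forge C9–C10 with retention at both carbons. The closest known reaction type is the Negishi hydrozirconation/alkenyl–alkenyl cross-coupling with ZnCl2 assistance for hindered alpha-substituted alkenyl metals. No ring is closed and no stereocentre is created; the elements set are the 8E alkene (syn addition) and the retained 10E alkene. The step needs chemoselectivity for the alkyne over the ring A triene and the polyene (alkynes are hydrozirconated far faster than internal alkenes, and 16 is added only after the hydride is consumed) and mildness toward the dodecaene (room temperature, neutral, dark).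

Step 15
Reactants: 23 O-tert-butyldimethylsilyl ether of the target
Product: 24 target, (3'S)-retro-carotenoid with ring A = (Z)-2,6,6-trimethylcyclohexa-2,4-dien-1-ylidene, ring B = (E)-(4S)-4-hydroxy-2,6,6-trimethylcyclohex-2-en-1-ylidene and an all-E 3,7,12,16-tetramethyloctadeca-2,4,6,8,10,12,14,16-octaene-1,18-diylidene chain
Conditions: Bu4NF, AcOH, THF, 0 °C to rt, dark
Reagents that add atoms: none
Why: Fluoride-mediated desilylation buffered with AcOH frees the C3' alcohol under non-acidic conditions that should neither ionise the allylic alcohol nor isomerise the polyene.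

**Compound list**

1 | (2E)-3-methylpent-2-en-4-yn-1-ol | C#C/C(C)=C/CO | starting material
2 | (2E,4E)-3-methyl-5-(tributylstannyl)penta-2,4-dien-1-ol | CCCC[Sn](CCCC)(CCCC)/C=C/C(C)=C/CO | intermediate
3 | (2E,4E)-3-methyl-5-(tributylstannyl)penta-2,4-dienal | CCCC[Sn](CCCC)(CCCC)/C=C/C(C)=C/C=O | intermediate
4 | (2E,4E,6E,8E)-3,8-dimethyldeca-2,4,6,8-tetraenedial | O=C/C=C(C)/C=C/C=C/C(C)=C/C=O | intermediate
5 | (1E,3E,5E,7E,9E,11E)-1,12-diiodo-4,9-dimethyldodeca-1,3,5,7,9,11-hexaene | I/C=C/C=C(C)/C=C/C=C/C(C)=C/C=C/I | intermediate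
6 | ketoisophorone | CC1=CC(=O)CC(C)(C)C1=O | starting material
7 | (4S)-4-hydroxy-2,6,6-trimethylcyclohex-2-en-1-one | CC1=C[C@@H](O)CC(C)(C)C1=O | intermediate
8 | (4S)-4-[(tert-butyldimethylsilyl)oxy]-2,6,6-trimethylcyclohex-2-en-1-one | CC1=C[C@@H](O[Si](C)(C)C(C)(C)C)CC(C)(C)C1=O | intermediate
9 | (4S)-4-[(tert-butyldimethylsilyl)oxy]-1-ethynyl-2,6,6-trimethylcyclohex-2-en-1-ol, C1 epimers | CC1=C[C@@H](O[Si](C)(C)C(C)(C)C)CC(C)(C)C1(O)C#C | intermediate
10 | (2E)-2-[(4S)-4-[(tert-butyldimethylsilyl)oxy]-2,6,6-trimethylcyclohex-2-en-1-ylidene]acetaldehyde | O=C/C=C1/C(C)=C[C@@H](O[Si](C)(C)C(C)(C)C)CC1(C)C | intermediate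
11 | tert-butyl{[(1S,4E)-4-(3,3-dibromoprop-2-en-1-ylidene)-3,5,5-trimethylcyclohex-2-en-1-yl]oxy}dimethylsilane | BrC(Br)=C/C=C1/C(C)=C[C@@H](O[Si](C)(C)C(C)(C)C)CC1(C)C | intermediate
12 | lithium acetylide of the ring B enyne | [Li]C#C/C=C1/C(C)=C[C@@H](O[Si](C)(C)C(C)(C)C)CC1(C)C | intermediate
13 | tert-butyl{[(1S,4E)-4-(but-2-yn-1-ylidene)-3,5,5-trimethylcyclohex-2-en-1-yl]oxy}dimethylsilane (ring B enyne) | CC#C/C=C1/C(C)=C[C@@H](O[Si](C)(C)C(C)(C)C)CC1(C)C | intermediate
14 | alkenylzirconocene chloride from 13 (Zr on C9', C7' trans to Zr) | C/C(=C\C=C1\C(C)=C[C@@H](O[Si](C)(C)C(C)(C)C)CC1(C)C)[Zr+2]Cl.c1cc[cH-]c1.c1cc[cH-]c1 | intermediate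
15 | alkenylzinc chloride from 13 | C/C(=C\C=C1\C(C)=C[C@@H](O[Si](C)(C)C(C)(C)C)CC1(C)C)[Zn]Cl | intermediate
16 | C27 iodide, tert-butyl{[(1S,4E)-4-[(2E,4E,6E,8E,10E,12E,14E)-15-iodo-3,7,12-trimethylpentadeca-2,4,6,8,10,12,14-heptaen-1-ylidene]-3,5,5-trimethylcyclohex-2-en-1-yl]oxy}dimethylsilane | I/C=C/C=C(C)/C=C/C=C/C(C)=C/C=C/C(C)=C/C=C1/C(C)=C[C@@H](O[Si](C)(C)C(C)(C)C)CC1(C)C | intermediate
17 | safranal | O=CC1=C(C)C=CCC1(C)C | starting material
18 | 1-(2,6,6-trimethylcyclohexa-1,3-dien-1-yl)but-2-yn-1-ol (racemic) | CC#CC(O)C1=C(C)C=CCC1(C)C | intermediate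
19 | 1-(2,6,6-trimethylcyclohexa-1,3-dien-1-yl)but-2-yn-1-yl methanesulfonate | CC#CC(OS(C)(=O)=O)C1=C(C)C=CCC1(C)C | intermediate
20 | (6Z)-6-(but-2-yn-1-ylidene)-1,5,5-trimethylcyclohexa-1,3-diene (ring A enyne) | CC1=CC=CC(C)(C)\C1=C/C#CC | intermediate
21 | alkenylzirconocene chloride from 20 (Zr on C9, C7 trans to Zr) | CC1=CC=CC(C)(C)\C1=C/C=C(\C)[Zr+2]Cl.c1cc[cH-]c1.c1cc[cH-]c1 | intermediate
22 | alkenylzinc chloride from 20 | CC1=CC=CC(C)(C)\C1=C/C=C(\C)[Zn]Cl | intermediate
23 | O-tert-butyldimethylsilyl ether of the target | CC1=CC=CC(C)(C)\C1=C/C=C(C)/C=C/C=C(C)/C=C/C=C/C(C)=C/C=C/C(C)=C/C=C1/C(C)=C[C@@H](O[Si](C)(C)C(C)(C)C)CC1(C)C | intermediate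
24 | target (CNP0202479.1) | CC1=CC=CC(C)(C)\C1=C/C=C(C)/C=C/C=C(C)/C=C/C=C/C(C)=C/C=C/C(C)=C/C=C1/C(C)=C[C@@H](O)CC1(C)C | target

**Step count:** 15 steps in total. The longest linear sequence is 9 steps (6 to 24: steps 5–11, 14, 15).

**Steps most likely to fail**

Step 14. The hydrozirconation may leak zirconium onto C8. The hindered methyl-bearing alkenyl metal may also transmetalate slowly, so that the dodecaene isomerises or decomposes before it couples. The fallback reverses the roles of the partners and sets out from 20 and 16. Hydrozirconation of 20 is quenched with I2 to give the vinyl iodide (6Z)-6-[(2E)-3-iodobut-2-en-1-ylidene]-1,5,5-trimethylcyclohexa-1,3-diene F1, which can be freed of any C8 regioisomer before use. Iodide 16 is converted with Bu3SnSnBu3 and Pd(PPh3)4 into the C27 stannane F2. A Stille–Migita coupling of F1 with F2 (Pd2(dba)3, AsPh3, CuI, DMF, rt, dark) then puts the hindered carbon on the oxidative-addition side and the unhindered terminal vinyl on tin, and returns to the route at 23.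

Step 13. Ionisation of the mesylate may be followed by proton loss from the C5 methyl instead of ring C2, or by methyl migration and aromatisation, and the exocyclic geometry may form without preference. The fallback avoids cations and sets out from 17. Vinylogous deprotonation of safranal at ring C2 with KN(SiMe3)2 (THF, −78 °C) and O-sulfonylation with PhNTf2 gives the trienyl triflate [(Z)-(2,6,6-trimethylcyclohexa-2,4-dien-1-ylidene)methyl] trifluoromethanesulfonate F3 (isomers separated). Sonogashira coupling of F3 with propyne (PdCl2(PPh3)2, CuI, Et3N, THF, rt) proceeds with retention and returns to the route at 20.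

Step 8. The 1,3-oxygen shift may run into the ring allyl system instead of along the alkyne, the allylic silyl ether may ionise under the Lewis-acidic catalysts, and the two exocyclic isomers may form in equal amounts. The fallback sets out from 8. Peterson olefination with lithiated (trimethylsilyl)acetonitrile (Me3SiCH2CN, LiN(i-Pr)2, THF, −78 °C to rt) gives the nitrile (2E)-2-[(4S)-4-[(tert-butyldimethylsilyl)oxy]-2,6,6-trimethylcyclohex-2-en-1-ylidene]acetonitrile F4 (isomers separated). Reduction with i-Bu2AlH (toluene, −78 °C) and hydrolysis of the aldimine returns to the route at 10.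

Further compounds
F1 | step 14 | (6Z)-6-[(2E)-3-iodobut-2-en-1-ylidene]-1,5,5-trimethylcyclohexa-1,3-diene | CC1=CC=CC(C)(C)\C1=C/C=C(\C)I
F2 | step 14 | C27 stannane, the tributylstannyl analogue of 16 | CCCC[Sn](CCCC)(CCCC)/C=C/C=C(C)/C=C/C=C/C(C)=C/C=C/C(C)=C/C=C1/C(C)=C[C@@H](O[Si](C)(C)C(C)(C)C)CC1(C)C
F3 | step 13 | [(Z)-(2,6,6-trimethylcyclohexa-2,4-dien-1-ylidene)methyl] trifluoromethanesulfonate | CC1=CC=CC(C)(C)\C1=C/OS(=O)(=O)C(F)(F)F
F4 | step 8 | (2E)-2-[(4S)-4-[(tert-butyldimethylsilyl)oxy]-2,6,6-trimethylcyclohex-2-en-1-ylidene]acetonitrile | N#C/C=C1/C(C)=C[C@@H](O[Si](C)(C)C(C)(C)C)CC1(C)C
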